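**Assumption:** the SMILES is read as the 4‑oxo/6‑hydroxy enol tautomer of the dearomatised farnesyl‑dimethylorsellinic acid; the stereocentre is (R), both internal alkenes are E, and keto/enol tautomers are treated as one compound.

## Retrosynthetic overview

1. The obvious disconnection, dearomative C‑farnesylation of a dimethylorsellinate, is avoided; the target comes from its fluoride‑labile 2‑(trimethylsilyl)ethyl (TMSE) ester.
2. The only carbocycle is formed last, by intramolecular Knoevenagel closure (C5→C6) of an acyclic 3,5,7‑triketo ester whose pre‑set quaternary carbon blocks aromatisation.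
3. The triketo ester comes from oxidation of a hydroxy diketo ester, made by acylating a 3‑oxopentanoate dianion with a quaternary β‑lactone (an acetoacetyl donor whose ketone is masked as the ring C–O).
4. The quaternary stereocentre is set by trans‑selective farnesylation of a β‑lactone enolate; the adjacent carbinol centre relays the chirality and is later oxidised away.
5. The lactone comes from methyl (R)‑3‑hydroxybutanoate. Ring order: temporary β‑lactone (step 3, opened in step 6), then the cyclohexadienone (step 8).

## Route

**Step 1**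
Reactants: 1 methyl (R)‑3‑hydroxybutanoate; 2 iodomethane
Product: 3 methyl (2R,3R)‑3‑hydroxy‑2‑methylbutanoate (anti)
Conditions: LDA (2.2 equiv), THF, −78 → −20 °C; then MeI, DMPU, −78 → 0 °C
Reagents that add atoms: iodomethane, CI
Why: Fráter–Seebach alkylation: the lithium‑chelated dianion is methylated anti to the C3 methyl; only the untouched (3R) carbinol centre matters later, because C2 is re‑enolised in step 4.

**Step 2**
Reactants: 3 methyl (2R,3R)‑3‑hydroxy‑2‑methylbutanoate
Product: 4 (2R,3R)‑3‑hydroxy‑2‑methylbutanoic acid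
Conditions: LiOH, THF/H2O, 0 °C → rt; then acidify to pH 2, extract with EtOAc
Reagents that add atoms: lithium hydroxide/water, [Li+].[OH-] / O
Why: Ordinary saponification of an unhindered ester; the carbinol centre is not touched.

**Step 3**
Reactants: 4 (2R,3R)‑3‑hydroxy‑2‑methylbutanoic acid
Product: 5 (3R,4R)‑3,4‑dimethyloxetan‑2‑one (trans; volatile, handle in solution or distil)
Conditions: PhSO2Cl, pyridine, 0 → 4 °C
Reagents that add atoms: none
Why: Adam β‑lactonisation by carboxyl activation (mixed sulfonic anhydride), so the hydroxyl oxygen attacks the acyl carbon and C4 keeps its (R) configuration.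

**Step 4**
Reactants: 5 (3R,4R)‑3,4‑dimethyloxetan‑2‑one; 6 (2E,6E)‑farnesyl bromide
Product: 7 (3R,4R)‑3,4‑dimethyl‑3‑[(2E,6E)‑3,7,11‑trimethyldodeca‑2,6,10‑trien‑1‑yl]oxetan‑2‑one
Conditions: LDA (1.05 equiv), THF, −78 °C (lactone added to base); then 6, −78 → −50 °C; chromatograph to remove the minor cis‑alkylated diastereomer
Reagents that add atoms: (2E,6E)‑farnesyl bromide, CC(C)=CCC/C(C)=C/CC/C(C)=C/CBr
Why: Mulzer‑type β‑lactone enolate alkylation: the planar four‑ring enolate cannot β‑eliminate at −78 °C and is attacked SN2 by the allylic bromide on the face trans to the C4 methyl, setting the (3R) quaternary centre; the minor diastereomer must be removed here because it would later become the enantiomer.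

**Step 5**
Reactants: 8 methyl 3‑oxopentanoate; 9 2‑(trimethylsilyl)ethanol
Product: 10 2‑(trimethylsilyl)ethyl 3‑oxopentanoate
Conditions: DMAP (cat.), toluene, reflux with removal of MeOH
Reagents that add atoms: 2‑(trimethylsilyl)ethanol, C[Si](C)(C)CCO
Why: Standard β‑keto ester transesterification (via the acylketene or DMAP acyl transfer), giving an ester that can be removed at the end with fluoride.

**Step 6**
Reactants: 7 the quaternary β‑lactone; 10 2‑(trimethylsilyl)ethyl 3‑oxopentanoate (as its dianion, 3 equiv)
Product: 11 2‑(trimethylsilyl)ethyl (6R,7R)‑7‑hydroxy‑4,6‑dimethyl‑3,5‑dioxo‑6‑[(2E,6E)‑3,7,11‑trimethyldodeca‑2,6,10‑trien‑1‑yl]octanoate (C4 epimers/enol forms)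
Conditions: 10, NaH then n‑BuLi, THF, 0 °C; add 7 at −78 °C, warm to −30 °C; AcOH quench at −78 °C, pH 7 work‑up; use crude
Reagents that add atoms: the dianion of 10, CCC(=O)CC(=O)OCC[Si](C)(C)C
Why: Proposed new method: Claisen‑type acyl–oxygen opening of the strained lactone by the γ‑carbon of a Weiler dianion; the lactone has no α‑H to enolise, SN2 at C4 is blocked by the adjacent quaternary carbon, and the product ketone is immediately deprotonated as a 1,3‑dicarbonyl so it cannot over‑add, while the C6 oxygen stays as an alkoxide so no ketone competes; the closest known reactions are opening of β‑lactones by ester enolates to δ‑hydroxy‑β‑keto esters and acylation of β‑keto ester dianions by esters and Weinreb amides.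

**Step 7**
Reactants: 11 the hydroxy diketo ester
Product: 12 2‑(trimethylsilyl)ethyl (6R)‑4,6‑dimethyl‑3,5,7‑trioxo‑6‑[(2E,6E)‑3,7,11‑trimethyldodeca‑2,6,10‑trien‑1‑yl]octanoate
Conditions: Dess–Martin periodinane (1.3 equiv), NaHCO3, CH2Cl2, 0 °C → rt; telescope without purification
Reagents that add atoms: none
Why: Buffered Dess–Martin oxidation of the secondary carbinol to the methyl ketone tolerates the triene and the silyl ester; the relay stereocentre is deliberately destroyed and the quaternary centre has no α‑H to epimerise.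

**Step 8**
Reactants: 12 the triketo ester
Product: 13 2‑(trimethylsilyl)ethyl (3R)‑6‑hydroxy‑2,3,5‑trimethyl‑4‑oxo‑3‑[(2E,6E)‑3,7,11‑trimethyldodeca‑2,6,10‑trien‑1‑yl]cyclohexa‑1,5‑diene‑1‑carboxylate
Conditions: Et3N (3 equiv), CH2Cl2, rt; then PPTS (cat.), 40 °C to complete dehydration
Reagents that add atoms: none
Why: Intramolecular Knoevenagel condensation (the aldol–dehydration used in biomimetic triketo‑ester cyclisations to resorcylates): the C2 methylene of the β‑keto ester attacks the C7 methyl ketone in the only six‑membered carbocyclisation available, and E1cB loss of water gives the vinylogous acid, which cannot aromatise because of the quaternary carbon.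

**Step 9**
Reactants: 13 the TMSE ester
Product: 14 (3R)‑6‑hydroxy‑2,3,5‑trimethyl‑4‑oxo‑3‑[(2E,6E)‑3,7,11‑trimethyldodeca‑2,6,10‑trien‑1‑yl]cyclohexa‑1,5‑diene‑1‑carboxylic acid (target)
Conditions: TBAF (3 equiv), THF, 0 °C → rt; cold pH 4 buffer work‑up
Reagents that add atoms: none
Why: Fluoride‑induced β‑elimination of the 2‑(trimethylsilyl)ethyl ester (loss of Me3SiF and ethylene) frees the acid without acid, Pd or heat, so the triene and the quaternary centre are untouched.

## Compound list

1 | methyl (R)‑3‑hydroxybutanoate | C[C@@H](O)CC(=O)OC | starting material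
2 | iodomethane | CI | starting material
3 | methyl (2R,3R)‑3‑hydroxy‑2‑methylbutanoate | C[C@@H](O)[C@@H](C)C(=O)OC | intermediate
4 | (2R,3R)‑3‑hydroxy‑2‑methylbutanoic acid | C[C@@H](O)[C@@H](C)C(=O)O | intermediate
5 | (3R,4R)‑3,4‑dimethyloxetan‑2‑one | C[C@H]1OC(=O)[C@@H]1C | intermediate
6 | (2E,6E)‑farnesyl bromide | CC(C)=CCC/C(C)=C/CC/C(C)=C/CBr | starting material
7 | (3R,4R)‑3‑farnesyl‑3,4‑dimethyloxetan‑2‑one | CC(C)=CCC/C(C)=C/CC/C(C)=C/C[C@@]1(C)C(=O)O[C@@H]1C | intermediate
8 | methyl 3‑oxopentanoate | CCC(=O)CC(=O)OC | starting material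
9 | 2‑(trimethylsilyl)ethanol | C[Si](C)(C)CCO | starting material
10 | 2‑(trimethylsilyl)ethyl 3‑oxopentanoate | CCC(=O)CC(=O)OCC[Si](C)(C)C | intermediate
11 | TMSE (6R,7R)‑6‑farnesyl‑7‑hydroxy‑4,6‑dimethyl‑3,5‑dioxooctanoate | CC(C)=CCC/C(C)=C/CC/C(C)=C/C[C@](C)([C@@H](C)O)C(=O)C(C)C(=O)CC(=O)OCC[Si](C)(C)C | intermediate
12 | TMSE (6R)‑6‑farnesyl‑4,6‑dimethyl‑3,5,7‑trioxooctanoate | CC(C)=CCC/C(C)=C/CC/C(C)=C/C[C@](C)(C(C)=O)C(=O)C(C)C(=O)CC(=O)OCC[Si](C)(C)C | intermediate
13 | TMSE (3R)‑3‑farnesyl‑6‑hydroxy‑2,3,5‑trimethyl‑4‑oxocyclohexa‑1,5‑diene‑1‑carboxylate | CC(C)=CCC/C(C)=C/CC/C(C)=C/C[C@@]1(C)C(=O)C(C)=C(O)C(C(=O)OCC[Si](C)(C)C)=C1C | intermediate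
14 | (3R)‑3‑farnesyl‑6‑hydroxy‑2,3,5‑trimethyl‑4‑oxocyclohexa‑1,5‑diene‑1‑carboxylic acid | CC(C)=CCC/C(C)=C/CC/C(C)=C/C[C@@]1(C)C(=O)C(C)=C(O)C(C(=O)O)=C1C | target

## Summary

Total steps: 9 (eight on the main line plus one reagent preparation, step 5).
Longest linear sequence: 8 steps (1 → 2 → 3 → 4 → 6 → 7 → 8 → 9).

Steps most likely to fail, with fallbacks:

1. **Step 6** (dianion opening of the hindered β‑lactone; risks are sluggish acyl attack, retro‑aldol of the aldolate, and hemiketal/dihydropyranone formation on work‑up). Fallback: open 7 with MeNH(OMe)·HCl/Me2AlCl to the β‑hydroxy Weinreb amide, protect the carbinol as its TES ether, and acylate the dianion of 10 with this acyclic amide; desilylate, then continue with steps 7–9.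
2. **Step 7** (oxidising a neopentyl carbinol in the presence of an enolised, hemiketal‑prone tricarbonyl). Fallback: carry the ketone instead of the carbinol into the coupling. Saponify 7, oxidise the β‑hydroxy acid to the 2,2‑disubstituted acetoacetic acid, activate it cold with Ghosez's reagent, and acylate the 1,3‑bis(trimethylsilyloxy)diene of 10 with the acid chloride; this gives 12 directly.
3. **Step 4** (lactone enolate stability and trans selectivity with only a methyl as the directing group). Fallback: set the quaternary centre on the open chain by a second Fráter–Seebach alkylation of the dianion of 3 with farnesyl bromide (same anti sense, giving the (2R,3R) hydroxy ester), then saponify and lactonise with PhSO2Cl/pyridine to reach 7.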